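**The ceiling.** If each J holds two Q, then the Q charged caps J in south and south-west at 60.0 % of the L charged, whatever the time. That cap is a yield on Q of 0.5. It is true but loose, so we ask the earlier runs how close they came.

| setting | gamma | theta | epsilon | south | south-west |
|---|---|---|---|---|---|
| L | 0.25 M | 0.25 M | 0.50 M | 0.25 M | 0.25 M |
| Q | 0.20 M | 0.45 M | 0.30 M | 0.300 M | 0.300 M |
| temperature | 105 °C | 116 °C | 105 °C | 100 °C | 120 °C |
| remark | run made earlier | run made earlier | run made earlier |  |  |
| time |  |  |  | 4.0 h | 4.0 h |

- gamma (time / h: J / %): 0.200: 0.9; 0.667: 5.5; 1.00: 9.1; 1.50: 11.9; 2.50: 14.3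
- theta (time / min: J / %): 5.00: 4.5; 20.0: 23.4; 25.0: 26.1; 40.0: 32.8; 60.0: 34.6
- epsilon (time / h: J / %): 0.200: 1.8; 0.667: 8.0; 1.00: 10.4; 1.50: 11.1; 2.50: 11.3

(readings scatter by 0.3 percentage points)

- steps that have been proposed: L + Q -> X; Q + X -> J; Q + J -> G; Q + G -> D; X -> Z; J <-> E

1. which of the two there is more of at the end, south (Z / J)
2. which of the two there is more of at the end, south-west (Z / J)
3. how much J is there at the end, in percent of the L charged: south
4. how much J is there at the end, in percent of the L charged: south-west

**The yield.** We compare the runs by amounts at one moment of each, not by whole curves. At the last readings, each with its scatter, J per Q charged is 0.179 in gamma, 0.192 in theta and 0.188 in epsilon. We call their mean, 0.186, w: moles of J per mole of Q charged at the last reading of a run.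

**Our bracket.** Multiplying by the charge ratio Q/L turns a yield into percent of L. Gamma, the lowest, gives a lower bound of 21.5 %. Theta, the highest, gives an upper bound of 23.1 %. These bounds are our own and assume that both flasks show at 4.0 h the yield the earlier runs showed at their last readings, although 100 °C and 120 °C lie outside the temperatures tried.

**The forecast.** It gives J 22 % (range 16 % to 28 %) in south, with more J than the other. It gives J 26 % (range 18 % to 34 %) in south-west, with more Z. Its ground is that “Plateaus occur when Q runs out”. Its south value falls inside our bracket, and its south-west value lies above it.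

**The result.** South ends with J 24.8 % and Z 18.4 %; south-west ends with J 14.2 % and Z 47.0 %.

    L + Q → X (k = 0.0390 /M/min, Ea = 101 kJ/mol)
    Q + X → J (k = 0.0590 /M/min, Ea = 90.0 kJ/mol)
    Q + J → G (k = 0.0150 /M/min, Ea = 80.0 kJ/mol)
    Q + G → D (k = 0.00390 /M/min, Ea = 81.0 kJ/mol)
    X → Z (k = 0.00380 /min, Ea = 122 kJ/mol)
    J ⇌ E (K = 1.50, k = 5.50 × 10⁻⁴ /min, Ea = 117 kJ/mol, ΔH = 11.0 kJ/mol)
    (constants at 100 °C)

**The yield again.** South's yield is 0.207, above our bracket, and south-west's is 0.118, below it. South-west, with Q, the limiting reagent, at 0.615 % of its charge, holds 12.4 % of the L charged as E. The repeat of south-west at 105 °C, the temperature of epsilon, gives J 24.1 %, a yield of 0.201 against w of 0.186.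

The earlier runs and the new flask come from a simulation on assumed constants, noise included.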